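**Retrosynthetic overview**
- Ring C is opened at O1–C2 and C2–C3: cyclodehydration of a 1,3-diketone made by Baker–Venkataraman acyl shift, leading back to acetophenone 13 (ring A) and acid 16 (ring B).
- The strategy rests on ring A: oxygen sits on four adjacent carbons (C6, C7, C8, C8a), C5 carries H and C4a the acyl carbon. The C7/C8 dimethoxy pair is the dimethoxy-alkene of dimethyl squarate.
- Ring A is disconnected at C4a–C8a: thermal ring expansion of the 4-alkenyl-4-hydroxycyclobutenone 8, made from dimethyl squarate and an (E)-alkenyllithium carrying the acetyl group as a dioxolane.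
- Ring order: ring A (step 5), then ring C (step 12); ring B is bought as 3-hydroxy-4,5-dimethoxybenzoic acid.

Key step: step 5

Assumption: the target is achiral, so the racemic carbinol centre of 8 needs no control; hydroquinones 11 and 12 are handled under argon in degassed solvents because they oxidise in air.

Step 1
Reactants: 1 4-(trimethylsilyl)but-3-yn-2-one
Product: 2 2-methyl-2-[(trimethylsilyl)ethynyl]-1,3-dioxolane
Conditions: TMSOCH2CH2OTMS (1.2 equiv), TMSOTf (5 mol%), CH2Cl2, −78 °C to −20 °C; pyridine quench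
Reagents that add atoms: 1,2-bis(trimethylsilyloxy)ethane, C[Si](C)(C)OCCO[Si](C)(C)C
Why: TMSOTf-catalysed acetalisation with the bis-silyl ether of the diol ketalises conjugated ketones at low temperature, and the silyl cap on the alkyne suppresses conjugate addition.

Step 2
Reactants: 2 2-methyl-2-[(trimethylsilyl)ethynyl]-1,3-dioxolane
Product: 3 2-ethynyl-2-methyl-1,3-dioxolane
Conditions: K2CO3 (0.2 equiv), MeOH, rt; extraction into pentane, careful concentration (volatile)
Reagents that add atoms: none
Why: Base-catalysed methanolytic C–Si cleavage (protodesilylation) of an alkynylsilane is reliable and leaves the base-stable ketal untouched.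

Step 3
Reactants: 3 2-ethynyl-2-methyl-1,3-dioxolane
Product: 5 (E)-2-(2-iodoethenyl)-2-methyl-1,3-dioxolane, via alkenylzirconocene chloride 4 (not isolated)
Conditions: Cp2Zr(H)Cl (1.2 equiv), THF, rt, dark; then I2 (1.1 equiv), 0 °C; Na2S2O3/NaHCO3 work-up
Reagents that add atoms: iodine, II
Why: Hydrozirconation–iodination: syn addition of Zr–H places zirconium on the terminal carbon away from the quaternary ketal carbon, and iodinolysis with retention should give the (E)-iodide.

Step 4
Reactants: 5 (E)-2-(2-iodoethenyl)-2-methyl-1,3-dioxolane; 6 dimethyl squarate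
Product: 8 racemic 4-hydroxy-2,3-dimethoxy-4-[(E)-2-(2-methyl-1,3-dioxolan-2-yl)ethenyl]cyclobut-2-en-1-one, via alkenyllithium 7 (not isolated)
Conditions: t-BuLi (2.0 equiv), Et2O, −78 °C; cannulated into 6 in THF, −78 °C; aq NH4Cl at −78 °C
Reagents that add atoms: none
Why: Iodine–lithium exchange retains the alkene geometry, and 1,2-addition of an organolithium to one of the two equivalent carbonyls of dimethyl squarate at −78 °C is the standard entry to 4-hydroxycyclobutenones; the new carbinol centre forms racemic and is erased later.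

Step 5
Reactants: 8 racemic 4-hydroxy-2,3-dimethoxy-4-[(E)-2-(2-methyl-1,3-dioxolan-2-yl)ethenyl]cyclobut-2-en-1-one
Product: 11 2,3-dimethoxy-5-(2-methyl-1,3-dioxolan-2-yl)benzene-1,4-diol, via (Z)-dienylketene 9 (not isolated), via cyclohexadienone 10 (not isolated)
Conditions: toluene (degassed), 110 °C, argon; crude product carried on under argon
Reagents that add atoms: none
Why: Moore rearrangement: thermal conrotatory 4π opening of the cyclobutenone C1–C4 bond turns the donor hydroxyl outward and the alkenyl arm inward, giving the (Z)-dienylketene 9. The ketene carbon (future C8a) then bonds to the distal alkene carbon (future C4a) in a disrotatory 6π electrocyclisation that closes ring A as cyclohexa-2,4-dienone 10, and enolisation of its C4a–H gives the aromatic hydroquinone 11. The closest known reaction type is the thermolysis of squarate-derived 4-alkenyl-4-hydroxycyclobutenones to hydroquinones. No stereocentre survives: the racemic carbinol centre of 8 and the transient sp3 centre of 10 are both erased on aromatisation. The selectivity needed is torquoselectivity (alkenyl inward), secured by the strong outward preference of the hydroxyl on the same carbon; regiochemistry is fixed by connectivity, so the squarate methoxy groups end at C7 and C8, the ketene oxygen at C8a (O1), the carbinol oxygen at C6 and hydrogen at C5. Degassed solvent under argon should keep the electron-rich hydroquinone from oxidising to the quinone.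

Step 6
Reactants: 11 2,3-dimethoxy-5-(2-methyl-1,3-dioxolan-2-yl)benzene-1,4-diol
Product: 12 1-(2,5-dihydroxy-3,4-dimethoxyphenyl)ethan-1-one
Conditions: 1 M HCl (aq), THF (degassed), rt, argon
Reagents that add atoms: water, O
Why: Acid-catalysed ketal hydrolysis is fast for an ortho-hydroxyaryl dioxolane, and the aryl methyl ethers are inert to dilute acid.

Step 7
Reactants: 12 1-(2,5-dihydroxy-3,4-dimethoxyphenyl)ethan-1-one
Product: 13 1-(2-hydroxy-3,4,5-trimethoxyphenyl)ethan-1-one
Conditions: MeI (1.05 equiv), K2CO3 (1.0 equiv), acetone, rt, argon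
Reagents that add atoms: iodomethane, CI
Why: Williamson etherification with limiting reagent: the hydroxyl ortho to the acetyl is tied up in a hydrogen bond to the carbonyl and is less acidic and less nucleophilic, so the free C5 hydroxyl should react first.

Step 8
Reactants: 14 3-hydroxy-4,5-dimethoxybenzoic acid
Product: 15 benzyl 3-(benzyloxy)-4,5-dimethoxybenzoate
Conditions: BnBr (2.3 equiv), K2CO3 (3 equiv), DMF, 60 °C
Reagents that add atoms: benzyl bromide, BrCc1ccccc1
Why: Double Williamson-type alkylation of phenoxide and carboxylate masks the ring B phenol so that it cannot compete in the later acylation.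

Step 9
Reactants: 15 benzyl 3-(benzyloxy)-4,5-dimethoxybenzoate
Product: 16 3-(benzyloxy)-4,5-dimethoxybenzoic acid
Conditions: NaOH (aq, 3 equiv), MeOH/THF, 60 °C; then 1 M HCl
Reagents that add atoms: sodium hydroxide, [Na+].[OH-]
Why: Saponification cleaves only the benzyl ester; the benzyl aryl ether is stable to hydroxide.

Step 10
Reactants: 13 1-(2-hydroxy-3,4,5-trimethoxyphenyl)ethan-1-one; 16 3-(benzyloxy)-4,5-dimethoxybenzoic acid
Product: 17 6-acetyl-2,3,4-trimethoxyphenyl 3-(benzyloxy)-4,5-dimethoxybenzoate
Conditions: EDC·HCl (1.5 equiv), DMAP (0.3 equiv), CH2Cl2, rt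
Reagents that add atoms: none
Why: Steglich esterification: the acylpyridinium formed from the O-acylisourea and DMAP is reactive enough to acylate the hindered, hydrogen-bonded phenol.

Step 11
Reactants: 17 6-acetyl-2,3,4-trimethoxyphenyl 3-(benzyloxy)-4,5-dimethoxybenzoate
Product: 18 1-[3-(benzyloxy)-4,5-dimethoxyphenyl]-3-(2-hydroxy-3,4,5-trimethoxyphenyl)propane-1,3-dione
Conditions: KOH (powdered, 3 equiv), pyridine, 50 °C; then 1 M HCl, 0 °C
Reagents that add atoms: none
Why: Baker–Venkataraman rearrangement: the methyl ketone enolate attacks the neighbouring aryl ester intramolecularly, and the O-to-C acyl shift is driven by formation of the phenoxide and diketonate.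

Step 12
Reactants: 18 1-[3-(benzyloxy)-4,5-dimethoxyphenyl]-3-(2-hydroxy-3,4,5-trimethoxyphenyl)propane-1,3-dione
Product: 19 2-[3-(benzyloxy)-4,5-dimethoxyphenyl]-6,7,8-trimethoxy-4H-chromen-4-one
Conditions: TsOH·H2O (0.1 equiv), toluene, reflux, Dean–Stark
Reagents that add atoms: none
Why: Acid-catalysed cyclodehydration: the phenol adds to the distal carbonyl to form a six-membered hemiketal, and loss of water closes ring C (O1–C2) as the chromone; catalytic sulfonic acid should spare the benzyl ether.

Step 13
Reactants: 19 2-[3-(benzyloxy)-4,5-dimethoxyphenyl]-6,7,8-trimethoxy-4H-chromen-4-one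
Product: 20 2-(3-hydroxy-4,5-dimethoxyphenyl)-6,7,8-trimethoxy-4H-chromen-4-one
Conditions: H2 (1 atm), 10% Pd/C, EtOAc/MeOH, rt, monitored closely
Reagents that add atoms: none
Why: Catalytic hydrogenolysis of the benzyl aryl ether frees the C3' phenol; the conjugated chromone C2=C3 bond should resist reduction at 1 atm and room temperature.

**Compound list**
1 | 4-(trimethylsilyl)but-3-yn-2-one | CC(=O)C#C[Si](C)(C)C | starting material
2 | 2-methyl-2-[(trimethylsilyl)ethynyl]-1,3-dioxolane | CC1(C#C[Si](C)(C)C)OCCO1 | intermediate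
3 | 2-ethynyl-2-methyl-1,3-dioxolane | CC1(C#C)OCCO1 | intermediate
4 | chlorobis(cyclopentadienyl)[(E)-2-(2-methyl-1,3-dioxolan-2-yl)ethenyl]zirconium | CC1(OCCO1)/C=C/[Zr](Cl)(C1C=CC=C1)C1C=CC=C1 | intermediate
5 | (E)-2-(2-iodoethenyl)-2-methyl-1,3-dioxolane | CC1(/C=C/I)OCCO1 | intermediate
6 | dimethyl squarate (3,4-dimethoxycyclobut-3-ene-1,2-dione) | COC1=C(OC)C(=O)C1=O | starting material
7 | [(E)-2-(2-methyl-1,3-dioxolan-2-yl)ethenyl]lithium | [Li]/C=C/C1(C)OCCO1 | intermediate
8 | racemic 4-hydroxy-2,3-dimethoxy-4-[(E)-2-(2-methyl-1,3-dioxolan-2-yl)ethenyl]cyclobut-2-en-1-one | COC1=C(OC)C(O)(/C=C/C2(C)OCCO2)C1=O | intermediate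
9 | (3Z,5E)-4-hydroxy-2,3-dimethoxy-6-(2-methyl-1,3-dioxolan-2-yl)hexa-1,3,5-trien-1-one | O=C=C(OC)/C(OC)=C(O)\C=C\C1(C)OCCO1 | intermediate
10 | racemic 4-hydroxy-2,3-dimethoxy-6-(2-methyl-1,3-dioxolan-2-yl)cyclohexa-2,4-dien-1-one | COC1=C(OC)C(O)=CC(C2(C)OCCO2)C1=O | intermediate
11 | 2,3-dimethoxy-5-(2-methyl-1,3-dioxolan-2-yl)benzene-1,4-diol | COc1c(O)cc(C2(C)OCCO2)c(O)c1OC | intermediate
12 | 1-(2,5-dihydroxy-3,4-dimethoxyphenyl)ethan-1-one | CC(=O)c1cc(O)c(OC)c(OC)c1O | intermediate
13 | 1-(2-hydroxy-3,4,5-trimethoxyphenyl)ethan-1-one | CC(=O)c1cc(OC)c(OC)c(OC)c1O | intermediate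
14 | 3-hydroxy-4,5-dimethoxybenzoic acid | O=C(O)c1cc(O)c(OC)c(OC)c1 | starting material
15 | benzyl 3-(benzyloxy)-4,5-dimethoxybenzoate | O=C(OCc1ccccc1)c1cc(OCc2ccccc2)c(OC)c(OC)c1 | intermediate
16 | 3-(benzyloxy)-4,5-dimethoxybenzoic acid | O=C(O)c1cc(OCc2ccccc2)c(OC)c(OC)c1 | intermediate
17 | 6-acetyl-2,3,4-trimethoxyphenyl 3-(benzyloxy)-4,5-dimethoxybenzoate | CC(=O)c1cc(OC)c(OC)c(OC)c1OC(=O)c1cc(OCc2ccccc2)c(OC)c(OC)c1 | intermediate
18 | 1-[3-(benzyloxy)-4,5-dimethoxyphenyl]-3-(2-hydroxy-3,4,5-trimethoxyphenyl)propane-1,3-dione | O=C(CC(=O)c1cc(OCc2ccccc2)c(OC)c(OC)c1)c1cc(OC)c(OC)c(OC)c1O | intermediate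
19 | 2-[3-(benzyloxy)-4,5-dimethoxyphenyl]-6,7,8-trimethoxy-4H-chromen-4-one | COc1cc2c(=O)cc(-c3cc(OCc4ccccc4)c(OC)c(OC)c3)oc2c(OC)c1OC | intermediate
20 | 2-(3-hydroxy-4,5-dimethoxyphenyl)-6,7,8-trimethoxy-4H-chromen-4-one | COc1cc(-c2cc(=O)c3cc(OC)c(OC)c(OC)c3o2)cc(O)c1OC | target

**Step count**
Total steps: 13. Longest linear sequence: 11 steps (steps 1 to 7, then 10 to 13).

**Steps most likely to fail**

Step 5. The electron-rich hydroquinone may oxidise to the quinone in hot toluene or on isolation, and any inward rotation of the free hydroxyl would divert the ketene into a furanone by lactonisation. Fallback, setting out from 8: the tertiary carbinol is O-methylated (MeI, Ag2O, K2CO3, MeCN, rt) to 2,3,4-trimethoxy-4-[(E)-2-(2-methyl-1,3-dioxolan-2-yl)ethenyl]cyclobut-2-en-1-one F1. Thermolysis of this ether in toluene at 110 °C should give 2,3,4-trimethoxy-6-(2-methyl-1,3-dioxolan-2-yl)phenol F2, a monophenol that cannot lactonise at the ketene stage and does not readily form a para-quinone. Hydrolysis with 1 M HCl in THF then returns to the route at 13, which also makes steps 6 and 7 unnecessary.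

Step 4. Iodine–lithium exchange may be incomplete, and the alkenyllithium may be consumed by tert-butyl iodide before it meets the squarate. Fallback, setting out from 3: hydrostannation (Bu3SnH, PdCl2(PPh3)2 2 mol%, THF, rt) should give (E)-tributyl[2-(2-methyl-1,3-dioxolan-2-yl)ethenyl]stannane F3, which can be purified and stored. Tin–lithium exchange with n-BuLi (THF, −78 °C) generates 7 beside inert tetrabutylstannane, and addition to 6 as in step 4 returns to the route at 8.

Step 7. Site selectivity may be poor, with methylation at the chelated hydroxyl or at both hydroxyls. Fallback, setting out from 12: exhaustive methylation (Me2SO4 excess, K2CO3, acetone, reflux) gives 1-(2,3,4,5-tetramethoxyphenyl)ethan-1-one F4. BCl3 (CH2Cl2, −78 °C to 0 °C) then cleaves only the methyl ether ortho to the carbonyl through a boron chelate, returning to the route at 13.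

**Further compounds**
F1 | step 5 | 2,3,4-trimethoxy-4-[(E)-2-(2-methyl-1,3-dioxolan-2-yl)ethenyl]cyclobut-2-en-1-one (racemic) | COC1=C(OC)C(OC)(/C=C/C2(C)OCCO2)C1=O
F2 | step 5 | 2,3,4-trimethoxy-6-(2-methyl-1,3-dioxolan-2-yl)phenol | COc1cc(C2(C)OCCO2)c(O)c(OC)c1OC
F3 | step 4 | (E)-tributyl[2-(2-methyl-1,3-dioxolan-2-yl)ethenyl]stannane | CCCC[Sn](CCCC)(CCCC)/C=C/C1(C)OCCO1
F4 | step 7 | 1-(2,3,4,5-tetramethoxyphenyl)ethan-1-one | CC(=O)c1cc(OC)c(OC)c(OC)c1OC
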